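**Retrosynthetic overview**
1. Feature: in indole B (the 5-hydroxyindole) C3a and C7a are adjacent benzenoid carbons and the C5 oxygen is para to C7a. An aryne across C3a–C7a with a sacrificial chlorine at C4 can therefore accept N1 at C7a and C3 at C3a from one TsNH–CH2–C(=O)–aryl unit.
2. The only ring formed, and formed last, is the pyrrole ring of indole B, by aryne annulation and dehydration. Hydrogenolysis (benzyl, chlorine) and Mg/MeOH (two tosyl groups) then finish the synthesis.
3. The keto sulfonamide is disconnected at the bond between ring C and C3 of indole A (Suzuki–Miyaura). Indole A and ring C are bought as intact rings (6-methoxyindole, 1,2,4,5-tetramethoxybenzene).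
4. The ring C partner comes from dibromination, a single bromine–lithium exchange, a chloroacetyl Weinreb amide and TsNH2. All organolithium chemistry is finished before the N-tosylindole is present.
5. The o-silylaryl triflate comes from 2-chlororesorcinol by bromination, mono-benzylation of the dianion, O-silylation and retro-Brook shift with triflation.

Key step: step 12

Remark: the target has no stereocentre. Ring C is symmetric about its 1,4-axis, so neither biaryl axis is stereogenic. The hydroxyindoline formed in the key step is racemic and its centre disappears on dehydration.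

**Route**

Step 1
Reactants: 1 6-methoxy-1H-indole
Product: 2 3-iodo-6-methoxy-1H-indole
Conditions: I2, KOH, DMF, rt, dark
Reagents that add atoms: iodine, [I][I]
Why: Electrophilic aromatic iodination of the indolide, in which C3 is by far the most nucleophilic carbon of an N-unprotected indole, so iodine should enter there and not at C5 or C7 next to the methoxy group.

Step 2
Reactants: 2 3-iodo-6-methoxy-1H-indole
Product: 3 3-iodo-6-methoxy-1-tosylindole
Conditions: TsCl, 50% aq NaOH, Bu4NHSO4 (catalytic), toluene, rt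
Reagents that add atoms: p-toluenesulfonyl chloride, Cc1ccc(cc1)S(=O)(=O)Cl
Why: Phase-transfer N-sulfonylation of the indole N–H, where the tosyl group stabilises the light-sensitive 3-iodoindole, survives the later palladium and fluoride steps, and keeps N1 of indole A from being arylated by the aryne.

Step 3
Reactants: 3 3-iodo-6-methoxy-1-tosylindole
Product: 4 6-methoxy-3-(4,4,5,5-tetramethyl-1,3,2-dioxaborolan-2-yl)-1-tosylindole
Conditions: B2pin2, PdCl2(dppf) (catalytic), KOAc, dioxane, 80 °C
Reagents that add atoms: bis(pinacolato)diboron, CC1(C)OB(OC1(C)C)B1OC(C)(C)C(C)(C)O1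
Why: Miyaura borylation, in which zerovalent palladium inserts into the carbon–iodine bond and acetate-assisted transmetalation delivers the pinacol boronate without any organolithium that could attack the sulfonyl group.

Step 4
Reactants: 5 1,2,4,5-tetramethoxybenzene
Product: 6 1,4-dibromo-2,3,5,6-tetramethoxybenzene
Conditions: Br2 (2.1 equiv), dry CH2Cl2, 0 °C → rt
Reagents that add atoms: bromine, BrBr
Why: Twofold electrophilic aromatic bromination, since the only two free positions are equivalent and each is ortho to two methoxy groups, while a dry and cold medium should hold back oxidative demethylation to the quinone.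

Step 5
Reactants: 6 1,4-dibromo-2,3,5,6-tetramethoxybenzene
Product: 8 1-(4-bromo-2,3,5,6-tetramethoxyphenyl)-2-chloroethan-1-one, via aryllithium 7 (not isolated)
Conditions: n-BuLi (1.0 equiv), THF, −78 °C; ClCH2C(O)N(OMe)Me, −78 → −20 °C; 1 M HCl
Reagents that add atoms: 2-chloro-N-methoxy-N-methylacetamide, CON(C)C(=O)CCl
Why: Bromine–lithium exchange followed by Weinreb ketone synthesis, where one equivalent of n-BuLi exchanges one of two equivalent bromines, the chelated tetrahedral adduct blocks over-addition, and acting before indole A is attached avoids competing C2-lithiation of an N-sulfonylindole.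

Step 6
Reactants: 8 1-(4-bromo-2,3,5,6-tetramethoxyphenyl)-2-chloroethan-1-one
Product: 9 N-[2-(4-bromo-2,3,5,6-tetramethoxyphenyl)-2-oxoethyl]-4-methylbenzenesulfonamide
Conditions: TsNH2 (3 equiv), K2CO3, NaI (catalytic), DMF, rt
Reagents that add atoms: p-toluenesulfonamide, Cc1ccc(cc1)S(N)(=O)=O
Why: SN2 N-alkylation of a sulfonamide by an α-halo ketone under Finkelstein catalysis, in which the excess of TsNH2 should suppress a second alkylation and the two ortho methoxy groups shield the carbonyl from attack.

Step 7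
Reactants: 9 N-[2-(4-bromo-2,3,5,6-tetramethoxyphenyl)-2-oxoethyl]-4-methylbenzenesulfonamide; 4 6-methoxy-3-(4,4,5,5-tetramethyl-1,3,2-dioxaborolan-2-yl)-1-tosylindole
Product: 10 N-{2-oxo-2-[2,3,5,6-tetramethoxy-4-(6-methoxy-1-tosylindol-3-yl)phenyl]ethyl}-4-methylbenzenesulfonamide
Conditions: Pd(OAc)2 (catalytic), SPhos, K3PO4, dioxane–H2O, 85 °C
Reagents that add atoms: none
Why: Suzuki–Miyaura coupling, in which the electron-rich biaryl phosphine promotes oxidative addition into the doubly ortho-substituted C–Br bond, the hindered partner is the halide because 2,6-dialkoxyarylboron compounds protodeboronate readily, and the sulfonamide merely rests as its potassium salt.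

Step 8
Reactants: 11 2-chlorobenzene-1,3-diol (2-chlororesorcinol)
Product: 12 4-bromo-2-chlorobenzene-1,3-diol
Conditions: NBS (1.0 equiv, slow addition), MeCN, −20 → 0 °C
Reagents that add atoms: N-bromosuccinimide, O=C1CCC(=O)N1Br
Why: Electrophilic aromatic bromination, where C4 and C6 are equivalent by symmetry and each is ortho to one hydroxyl and para to the other while C5 is meta to both, so one equivalent of NBS should give a single monobromide.

Step 9
Reactants: 12 4-bromo-2-chlorobenzene-1,3-diol
Product: 14 3-(benzyloxy)-6-bromo-2-chlorophenol, via disodium diolate 13 (not isolated)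
Conditions: NaH (2.2 equiv), DMF, 0 °C; BnBr (1.0 equiv), 0 °C → rt; 1 M HCl
Reagents that add atoms: benzyl bromide, BrCc1ccccc1
Why: Williamson ether synthesis on the dianion, in which the oxygen flanked by chlorine and hydrogen is the more basic and less hindered one and should take up the single equivalent of benzyl bromide, while the oxygen between chlorine and bromine stays free.

Step 10
Reactants: 14 3-(benzyloxy)-6-bromo-2-chlorophenol
Product: 15 [3-(benzyloxy)-6-bromo-2-chlorophenoxy]trimethylsilane
Conditions: HMDS, THF, 70 °C; evaporate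
Reagents that add atoms: hexamethyldisilazane, C[Si](C)(C)N[Si](C)(C)C
Why: O-Silylation of a phenol with HMDS, which releases only ammonia so that the moisture-sensitive silyl ether can be used directly after evaporation.

Step 11
Reactants: 15 [3-(benzyloxy)-6-bromo-2-chlorophenoxy]trimethylsilane
Product: 17 3-(benzyloxy)-2-chloro-6-(trimethylsilyl)phenyl trifluoromethanesulfonate, via lithium phenolate 16 (not isolated)
Conditions: n-BuLi, THF, −78 °C; Tf2O, −78 → 0 °C
Reagents that add atoms: trifluoromethanesulfonic anhydride, O=S(=O)(OS(=O)(=O)C(F)(F)F)C(F)(F)F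
Why: Bromine–lithium exchange, faster at −78 °C than deprotonation of the benzylic CH2, followed by retro-Brook rearrangement (1,3 O→C silyl shift) and O-triflation of the lithium phenolate, which is the standard entry to o-silylaryl triflates.

Step 12
Reactants: 10 N-{2-oxo-2-[2,3,5,6-tetramethoxy-4-(6-methoxy-1-tosylindol-3-yl)phenyl]ethyl}-4-methylbenzenesulfonamide; 17 3-(benzyloxy)-2-chloro-6-(trimethylsilyl)phenyl trifluoromethanesulfonate
Product: 20 5-(benzyloxy)-4-chloro-3-[2,3,5,6-tetramethoxy-4-(6-methoxy-1-tosylindol-3-yl)phenyl]-1-tosylindole, via aryne 18 (not isolated), via 3-hydroxyindoline 19 (not isolated)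
Conditions: CsF (4 equiv), THF–MeCN (5:1), 50 °C, 17 (1.6 equiv) added slowly; filter, concentrate; p-TsOH·H2O (catalytic), CH2Cl2, rt
Reagents that add atoms: none
Why: Fluoride attacks silicon of 17 and triflate departs to release aryne 18, the sulfonamide nitrogen of 10 (deprotonated by CsF) adds to the aryne carbon remote from chlorine (future C7a, forming N1–C7a), the aryl anion thus placed next to chlorine (future C3a) attacks the tethered ketone (forming C3–C3a) to give 19, and p-TsOH then ionises the doubly benzylic C3–OH so that loss of a C2 proton aromatises the new pyrrole ring. The closest known reaction type is the heteroannulation of arynes with α-amino ketones to indoles (an aryne version of the Bischler–Möhlau synthesis), backed by the fluoride-mediated N-arylation of sulfonamides with o-silylaryl triflates and by the acridine synthesis from arynes and 2-aminoaryl ketones. The single ring closed, the pyrrole ring of indole B, forms by 5-exo-trig attack of the C3a anion on the carbonyl carbon. The carbinol centre C3 of 19 arises racemic and is erased by the dehydration, so no stereocontrol is required. The selectivity needed is the orientation of addition: the C–Cl bond distorts the aryne so that the distal carbon is the more linear and electrophilic terminus, the charge develops ortho to chlorine and meta to the benzyloxy oxygen where induction stabilises it, and chlorine also shields the proximal carbon, so all three effects send nitrogen to C7a, para to the C5 oxygen. A THF-rich medium and slow addition of 17 keep proton donors scarce, so that closure on the ketone, which is flanked by two ortho methoxy groups, should outrun protonation of the aryl anion.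

Step 13
Reactants: 20 5-(benzyloxy)-4-chloro-3-[2,3,5,6-tetramethoxy-4-(6-methoxy-1-tosylindol-3-yl)phenyl]-1-tosylindole
Product: 21 3-[2,3,5,6-tetramethoxy-4-(6-methoxy-1-tosylindol-3-yl)phenyl]-1-tosylindol-5-ol
Conditions: H2 (1 atm), 10% Pd/C, THF–MeOH, rt; then Et3N (3 equiv), H2, rt
Reagents that add atoms: none
Why: Catalytic hydrogenolysis cleaves the aryl benzyl ether in the neutral first stage, and after addition of Et3N, which binds HCl and accelerates reduction of the C–Cl bond, Pd/C hydrodechlorination removes the C4 chlorine, while tosyl groups, methyl ethers and both indole rings are inert at one atmosphere.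

Step 14
Reactants: 21 3-[2,3,5,6-tetramethoxy-4-(6-methoxy-1-tosylindol-3-yl)phenyl]-1-tosylindol-5-ol
Product: 22 3-[2,3,5,6-tetramethoxy-4-(6-methoxy-1H-indol-3-yl)phenyl]-1H-indol-5-ol (target)
Conditions: Mg turnings (excess), MeOH–THF, sonication, rt, argon; aq NH4Cl
Reagents that add atoms: none
Why: Reductive N-desulfonylation by single-electron transfer from magnesium in methanol, which cleaves both indole N–S bonds as sulfinate and leaves aryl methyl ethers and the phenol untouched, with argon protecting the oxidisable 5-hydroxyindole.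

**Compound list**
1 | 6-methoxy-1H-indole | COc1ccc2cc[nH]c2c1 | starting material
2 | 3-iodo-6-methoxy-1H-indole | COc1ccc2c(I)c[nH]c2c1 | intermediate
3 | 3-iodo-6-methoxy-1-tosylindole | COc1ccc2c(I)cn(S(=O)(=O)c3ccc(C)cc3)c2c1 | intermediate
4 | 6-methoxy-3-(4,4,5,5-tetramethyl-1,3,2-dioxaborolan-2-yl)-1-tosylindole | COc1ccc2c(B3OC(C)(C)C(C)(C)O3)cn(S(=O)(=O)c3ccc(C)cc3)c2c1 | intermediate
5 | 1,2,4,5-tetramethoxybenzene | COc1cc(OC)c(OC)cc1OC | starting material
6 | 1,4-dibromo-2,3,5,6-tetramethoxybenzene | COc1c(Br)c(OC)c(OC)c(Br)c1OC | intermediate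
7 | (4-bromo-2,3,5,6-tetramethoxyphenyl)lithium | [Li]c1c(OC)c(OC)c(Br)c(OC)c1OC | intermediate (not isolated)
8 | 1-(4-bromo-2,3,5,6-tetramethoxyphenyl)-2-chloroethan-1-one | COc1c(Br)c(OC)c(OC)c(C(=O)CCl)c1OC | intermediate
9 | N-[2-(4-bromo-2,3,5,6-tetramethoxyphenyl)-2-oxoethyl]-4-methylbenzenesulfonamide | COc1c(Br)c(OC)c(OC)c(C(=O)CNS(=O)(=O)c2ccc(C)cc2)c1OC | intermediate
10 | N-{2-oxo-2-[2,3,5,6-tetramethoxy-4-(6-methoxy-1-tosylindol-3-yl)phenyl]ethyl}-4-methylbenzenesulfonamide | COc1ccc2c(-c3c(OC)c(OC)c(C(=O)CNS(=O)(=O)c4ccc(C)cc4)c(OC)c3OC)cn(S(=O)(=O)c3ccc(C)cc3)c2c1 | intermediate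
11 | 2-chlorobenzene-1,3-diol | Oc1cccc(O)c1Cl | starting material
12 | 4-bromo-2-chlorobenzene-1,3-diol | Oc1ccc(Br)c(O)c1Cl | intermediate
13 | disodium 4-bromo-2-chlorobenzene-1,3-diolate | [Na+].[Na+].[O-]c1ccc(Br)c([O-])c1Cl | intermediate (not isolated)
14 | 3-(benzyloxy)-6-bromo-2-chlorophenol | Oc1c(Br)ccc(OCc2ccccc2)c1Cl | intermediate
15 | [3-(benzyloxy)-6-bromo-2-chlorophenoxy]trimethylsilane | C[Si](C)(C)Oc1c(Br)ccc(OCc2ccccc2)c1Cl | intermediate
16 | lithium 3-(benzyloxy)-2-chloro-6-(trimethylsilyl)phenolate | [Li]Oc1c([Si](C)(C)C)ccc(OCc2ccccc2)c1Cl | intermediate (not isolated)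
17 | 3-(benzyloxy)-2-chloro-6-(trimethylsilyl)phenyl trifluoromethanesulfonate | C[Si](C)(C)c1ccc(OCc2ccccc2)c(Cl)c1OS(=O)(=O)C(F)(F)F | intermediate
18 | 4-(benzyloxy)-3-chlorobenzyne | ClC1=C(OCc2ccccc2)C=CC#C1 | intermediate (not isolated)
19 | 5-(benzyloxy)-4-chloro-3-[2,3,5,6-tetramethoxy-4-(6-methoxy-1-tosylindol-3-yl)phenyl]-1-tosylindolin-3-ol (racemic) | COc1ccc2c(-c3c(OC)c(OC)c(C4(O)CN(S(=O)(=O)c5ccc(C)cc5)c5ccc(OCc6ccccc6)c(Cl)c54)c(OC)c3OC)cn(S(=O)(=O)c3ccc(C)cc3)c2c1 | intermediate (not isolated)
20 | 5-(benzyloxy)-4-chloro-3-[2,3,5,6-tetramethoxy-4-(6-methoxy-1-tosylindol-3-yl)phenyl]-1-tosylindole | COc1ccc2c(-c3c(OC)c(OC)c(-c4cn(S(=O)(=O)c5ccc(C)cc5)c5ccc(OCc6ccccc6)c(Cl)c45)c(OC)c3OC)cn(S(=O)(=O)c3ccc(C)cc3)c2c1 | intermediate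
21 | 3-[2,3,5,6-tetramethoxy-4-(6-methoxy-1-tosylindol-3-yl)phenyl]-1-tosylindol-5-ol | COc1ccc2c(-c3c(OC)c(OC)c(-c4cn(S(=O)(=O)c5ccc(C)cc5)c5ccc(O)cc45)c(OC)c3OC)cn(S(=O)(=O)c3ccc(C)cc3)c2c1 | intermediate
22 | 3-[2,3,5,6-tetramethoxy-4-(6-methoxy-1H-indol-3-yl)phenyl]-1H-indol-5-ol | COc1ccc2c(-c3c(OC)c(OC)c(-c4c[nH]c5ccc(O)cc45)c(OC)c3OC)c[nH]c2c1 | target

**Total step count:** 14
**Longest linear sequence:** 7 steps (for example steps 1, 2, 3, 7, 12, 13, 14; the ring C branch and the aryne branch are equally long)

**Steps most likely to fail**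

Step 12. The aryl anion may be protonated before it reaches the ketone, which is crowded by two ortho methoxy groups, so the reaction could stop at simple N-arylation. The ortho-chloroaryl anion may also expel chloride, and the orientation of addition may erode.

The fallback sets out from dibromide 6 and comes back to the route at 21. Indole B is bought as a ring and joined by cross-coupling instead of being built.
- Commercial 5-benzyloxyindole is iodinated (I2, KOH, DMF) to 5-(benzyloxy)-3-iodo-1H-indole F1.
- F1 is N-tosylated (TsCl, aq NaOH, Bu4NHSO4) to 5-(benzyloxy)-3-iodo-1-tosylindole F2.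
- F2 is borylated (B2pin2, PdCl2(dppf), KOAc) to 5-(benzyloxy)-3-(4,4,5,5-tetramethyl-1,3,2-dioxaborolan-2-yl)-1-tosylindole F3.
- Suzuki–Miyaura coupling of F3 with an excess of 6 (Pd(OAc)2, SPhos, K3PO4) should give 5-(benzyloxy)-3-(4-bromo-2,3,5,6-tetramethoxyphenyl)-1-tosylindole F4.
- A second coupling with boronate 4 should give 5-(benzyloxy)-3-[2,3,5,6-tetramethoxy-4-(6-methoxy-1-tosylindol-3-yl)phenyl]-1-tosylindole F5.
- Hydrogenolysis of F5 (H2, Pd/C) should give 21.

Step 7. Oxidative addition into the electron-rich, doubly ortho-substituted C–Br bond may be slow. Protodeboronation of the indolyl boronate, base-induced loss of the tosyl group, or binding of the sulfonamide anion to palladium could then overtake the coupling.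

The fallback sets out from dibromide 6 (through aryllithium 7) and iodide 3, and comes back at 10. Both the polarity and the order of events are reversed.
- Aryllithium 7 is transmetalated with ZnCl2 to (4-bromo-2,3,5,6-tetramethoxyphenyl)zinc chloride F6.
- Negishi coupling of F6 with 3 (Pd(OAc)2, SPhos, THF, 50 °C) should give 3-(4-bromo-2,3,5,6-tetramethoxyphenyl)-6-methoxy-1-tosylindole F7. Here oxidative addition occurs at the unhindered carbon–iodine bond and neither base nor water is present.
- Bromine–lithium exchange (n-BuLi, THF, −95 °C) gives [2,3,5,6-tetramethoxy-4-(6-methoxy-1-tosylindol-3-yl)phenyl]lithium F8. Contact time is kept short so that the sulfonylindole is not metalated at C2.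
- The chloroacetyl Weinreb amide converts F8 into 2-chloro-1-[2,3,5,6-tetramethoxy-4-(6-methoxy-1-tosylindol-3-yl)phenyl]ethan-1-one F9.
- TsNH2, K2CO3 and NaI in DMF then lead to 10.

Step 13. Hydrodechlorination may stall. The C4–Cl bond lies between the C5 oxygen and the perpendicular ring C, so the arene cannot lie flat on the palladium surface. The amine may also slow the debenzylation.

The fallback sets out from 20 and comes back at target 22. The reductive cleavages are separated and the chlorine is removed in solution.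
- Mg in MeOH first removes both tosyl groups, which would otherwise partly solvolyse under the next conditions. This gives 5-(benzyloxy)-4-chloro-3-[2,3,5,6-tetramethoxy-4-(6-methoxy-1H-indol-3-yl)phenyl]-1H-indole F10.
- Homogeneous hydrodechlorination (Pd(OAc)2, 2-(di-tert-butylphosphino)biphenyl, HCO2Na, MeOH, 65 °C) should give 5-(benzyloxy)-3-[2,3,5,6-tetramethoxy-4-(6-methoxy-1H-indol-3-yl)phenyl]-1H-indole F11. A monoligated zerovalent palladium centre can reach the buried bond.
- Neutral hydrogenolysis (H2, Pd/C) then gives 22.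

**Further compounds**
F1 | step 12 | 5-(benzyloxy)-3-iodo-1H-indole | Ic1c[nH]c2ccc(OCc3ccccc3)cc12
F2 | step 12 | 5-(benzyloxy)-3-iodo-1-tosylindole | Cc1ccc(cc1)S(=O)(=O)n1cc(I)c2cc(OCc3ccccc3)ccc12
F3 | step 12 | 5-(benzyloxy)-3-(4,4,5,5-tetramethyl-1,3,2-dioxaborolan-2-yl)-1-tosylindole | Cc1ccc(cc1)S(=O)(=O)n1cc(B2OC(C)(C)C(C)(C)O2)c2cc(OCc3ccccc3)ccc12
F4 | step 12 | 5-(benzyloxy)-3-(4-bromo-2,3,5,6-tetramethoxyphenyl)-1-tosylindole | COc1c(Br)c(OC)c(OC)c(-c2cn(S(=O)(=O)c3ccc(C)cc3)c3ccc(OCc4ccccc4)cc23)c1OC
F5 | step 12 | 5-(benzyloxy)-3-[2,3,5,6-tetramethoxy-4-(6-methoxy-1-tosylindol-3-yl)phenyl]-1-tosylindole | COc1ccc2c(-c3c(OC)c(OC)c(-c4cn(S(=O)(=O)c5ccc(C)cc5)c5ccc(OCc6ccccc6)cc45)c(OC)c3OC)cn(S(=O)(=O)c3ccc(C)cc3)c2c1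
F6 | step 7 | (4-bromo-2,3,5,6-tetramethoxyphenyl)zinc chloride | Cl[Zn]c1c(OC)c(OC)c(Br)c(OC)c1OC
F7 | step 7 | 3-(4-bromo-2,3,5,6-tetramethoxyphenyl)-6-methoxy-1-tosylindole | COc1ccc2c(-c3c(OC)c(OC)c(Br)c(OC)c3OC)cn(S(=O)(=O)c3ccc(C)cc3)c2c1
F8 | step 7 | [2,3,5,6-tetramethoxy-4-(6-methoxy-1-tosylindol-3-yl)phenyl]lithium | COc1ccc2c(-c3c(OC)c(OC)c([Li])c(OC)c3OC)cn(S(=O)(=O)c3ccc(C)cc3)c2c1
F9 | step 7 | 2-chloro-1-[2,3,5,6-tetramethoxy-4-(6-methoxy-1-tosylindol-3-yl)phenyl]ethan-1-one | COc1ccc2c(-c3c(OC)c(OC)c(C(=O)CCl)c(OC)c3OC)cn(S(=O)(=O)c3ccc(C)cc3)c2c1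
F10 | step 13 | 5-(benzyloxy)-4-chloro-3-[2,3,5,6-tetramethoxy-4-(6-methoxy-1H-indol-3-yl)phenyl]-1H-indole | COc1ccc2c(-c3c(OC)c(OC)c(-c4c[nH]c5ccc(OCc6ccccc6)c(Cl)c45)c(OC)c3OC)c[nH]c2c1
F11 | step 13 | 5-(benzyloxy)-3-[2,3,5,6-tetramethoxy-4-(6-methoxy-1H-indol-3-yl)phenyl]-1H-indole | COc1ccc2c(-c3c(OC)c(OC)c(-c4c[nH]c5ccc(OCc6ccccc6)cc45)c(OC)c3OC)c[nH]c2c1
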